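**Time and charge.** Ask first how long each flask runs, then what its reagent can pay for: ochre and amber differ in both.

| setting | cedar | alder | ochre | amber |
|---|---|---|---|---|
| starting material | 0.0050 M | 0.0050 M | 0.0050 M | 0.0050 M |
| reagent | 4.9 mM | 15 mM | 6.50 mM | 20.0 mM |
| protic impurity | 0.10 mM | 0.10 mM | 0.100 mM | 0.100 mM |
| remark | run made earlier | run made earlier |  |  |
| time |  |  | 3.0 min | 0.80 min |

| run | time / min | target / % |
|---|---|---|
| cedar | 0.200 | 0 |
| cedar | 0.667 | 3.4 |
| cedar | 1.00 | 4.3 |
| cedar | 1.50 | 6.2 |
| cedar | 2.50 | 6.0 |
| cedar | 3.00 | 4.7 |
| alder | 0.500 | 7.9 |
| alder | 1.00 | 12.2 |
| alder | 1.50 | 13.9 |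
| alder | 2.00 | 15.8 |
| alder | 2.50 | 13.1 |
| alder | 3.00 | 15.4 |

(standard deviation of a reading: 1 percentage point)

- what may be going on: starting material -> intermediate A; reagent + intermediate A -> intermediate B; reagent + intermediate B -> target; reagent + intermediate A -> side product; starting material + protic impurity -> quenched substrate

1. which of the two ends with the higher amount of target, in percent of the starting material charged ("neither" if they lie within 2 percentage points) (ochre / amber / neither)
2. target at the end, in percent of the starting material charged, ochre
3. target at the end, in percent of the starting material charged, amber

**Reagent balance.** Write the balance of the reagent. Starting material ending as side product takes one reagent; starting material ending as target takes two, through intermediate B. Read the target share from the level of the alder run, the mean of its last 3 readings: 14.8%. Then the charged starting material, times one plus that share, gives the reagent need: 5.74 mM.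

**Turning reagent.** Cedar's charge of 4.9 mM is less than the need, and its reading at 2.50 min is 6.0%. Ochre's 6.50 mM is more than the need, by a surplus of 0.762 mM. Expect ochre below the alder level, slowed at the last step, and commit to no closer number.

**Turning time.** Alder stands at 12.2% after 1.00 min. Assume an exponential approach at that pace, and my reckoning for amber at 0.80 min gives 11.1%.

**Turning impurity.** Its charge can divert at most 2.00% of the starting material.

**The forecast.** It gives 10% for ochre and 12.5% for amber, above my figure, and names amber. Its ground on ochre: “A consumes about 4.9 mM, leaving only about 1.2 mM reagent to push B to target”.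

**The result.** Ochre ends at 12.7% and amber at 12.0%, so the answer is neither within 2 percentage points.

    starting material → intermediate A (k = 0.0401 s⁻¹)
    reagent + intermediate A → intermediate B (k = 18.3 L mol⁻¹ s⁻¹)
    reagent + intermediate B → target (k = 8.35 L mol⁻¹ s⁻¹)
    reagent + intermediate A → side product (k = 99.6 L mol⁻¹ s⁻¹)
    starting material + protic impurity → quenched substrate (k = 27.2 L mol⁻¹ s⁻¹)

**The comparison.** The need leaves 11.7% of ochre's reagent and 71.3% of amber's; the flasks hold 12.9% and 71.7% after 30.0 min and 8.00 min. Set the half-life of starting material by its passing into intermediate A, 0.288 min, against each end: amber at 0.800 min has run 2.78 half-lives and holds 14.2% starting material, while ochre at 3.00 min has run 10.4 half-lives and holds 0.0702% starting material and 2.53% intermediate B.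

**A neighbour.** Charge a flask like ochre with 2.60 mM of reagent, less than the need of 5.74 mM: here reagent is the limiting reagent. After 3.00 min it computes to 0% reagent, 0.858% target and 46.9% intermediate A.

(The earlier runs and the new flask were generated by integration for substances that don't exist; scatter was added.)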